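Wednesday's flask holds 10 mM of first end groups against 9.50 mM of second end groups, and each link uses one of each, so second end groups are the limiting reagent and links can reach 95.0% of the first end groups charged. This ratio of the two charges is the ceiling; equal charges, a ratio of one, are the zero of its scale.

| flask | first end groups | second end groups | scavenger | remark | time |
|---|---|---|---|---|---|
| Wednesday's | 10 mM | 9.5 mM | 8 mM | the very flask that is asked about, followed so far |  |
| Friday's | 15 mM | 9.5 mM | 8 mM | run made earlier |  |
| flask | 10 mM | 9.50 mM | 8.00 mM |  | 10 d |

- Wednesday's (time / d: first end groups / %, links / %): 0.333: 39, 59; 0.500: 32, 65; 0.833: 28, 82; 1.04: 23, 78; 1.67: 15, 82; 2.50: 13, 86; 4.00: 10, 89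
- Friday's (time / d: first end groups / %, links / %): 0.333: 50, 50; 0.500: 47, 54; 0.833: 41, 57; 1.04: 39, 63; 1.67: 38, 63; 2.50: 42, 61; 4.00: 38, 62

(each reading ± 2 percentage points)

- for released group the idle adduct is counted in
- the numbers in the tables scatter with a standard deviation of 2 percentage points
- steps thought possible: first end groups + second end groups <-> links + released group; first end groups + released group -> side product; second end groups + released group <-> idle adduct; second end groups <-> dormant form; scavenger + released group -> scavenged by-product
- the earlier runs do not show how much of second end groups is bound; that part of a forecast is a guess

1. part of the first end groups that has reacted at 10 d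
2. share of free second end groups in free second end groups and idle adduct together, at 10 d

Friday's flask, with 15 mM of first end groups on the same second end groups, has a ceiling of 63.3%, and its links read 62% at 4.00 d, which is 9.30 mM. Wednesday's links read 89% at 4.00 d, which is 8.90 mM. In both runs the links approach the same charge of second end groups, at two different charges of first end groups. The reckoning here therefore puts c, the part of first end groups reacted at 10 d, under the ceiling of 95.0% and near the 90.0% reacted that Wednesday's last reading shows, a reading that carries a scatter of 2 percentage points; it gives no figure for fr.

The forecast gives 90% for c, since Wednesday's last point is, in its words, “already there, with perhaps slight creep left”, and 60% for fr as a guess.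

Wednesday's flask gives 89.3% for c, within the forecast's margin, and 95.4% for fr, higher than the forecast.

    first end groups + second end groups ⇌ links + released group (K = 130, k = 23.0 M⁻¹ h⁻¹)
    first end groups + released group → side product (k = 0.160 M⁻¹ h⁻¹)
    second end groups + released group ⇌ idle adduct, settled at all times (K = 56.0 M⁻¹)
    second end groups ⇌ dormant form (K = 6.60, k = 0.00620 h⁻¹)
    scavenger + released group → scavenged by-product (k = 240 M⁻¹ h⁻¹)

At 10.0 d, c in Wednesday's flask stands 5.7 points under the ceiling of 95.0%, and the dormant form then holds 0.542 mM of second end groups, which is 5.42% of the first end groups charged. A neighbouring flask has 2.4 mM of second end groups on the same first end groups, so its ceiling is 24.0%; at 10.0 d its c is 23.4%, its dormant form holds 0.0577 mM, and 77% of the first end groups charged remain.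

All runs come from a simulation on assumed constants.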